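The slow tail of these runs is where the question lies: at the end, ring is a small fraction of the charge, and its amount in mM is that fraction times the charge.

| flask | starting material | remark | time |
|---|---|---|---|
| noon | 0.37 mM | run made earlier |  |
| dawn | 0.60 mM | run made earlier |  |
| south-west | 0.30 mM |  | 5.0 min |
| south-east | 0.50 mM |  | 5.0 min |
| north | 0.80 mM |  | 5.0 min |

| run | time / min | ring / % | starting material / % |
|---|---|---|---|
| noon | 0.667 | 18.2 | 31.6 |
| noon | 2.00 | 10.1 | 17.7 |
| noon | 3.00 | 8.3 | 13.9 |
| noon | 5.00 | 5.2 | 10.2 |
| dawn | 0.667 | 14.4 | 25.0 |
| dawn | 2.00 | 7.8 | 12.3 |
| dawn | 3.00 | 5.8 | 9.4 |
| dawn | 5.00 | 4.0 | 7.3 |

(readings scatter by 0.5 percentage points)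

- a species is counted by the starting material in it: one open dimer counts as two
- reactions considered so far: starting material <-> ring; ring <-> isomer of the product; starting material -> decomposition product; 2 starting material -> open dimer
- "hardly changes" means that all values lie within two and a half points (for a concentration: within two and a half percent of the largest)

* [ring] at the end for south-west, south-east, north, in this order
* how the row runs (falls all the way / falls, then rises / rises, then falls / rises all the way / hardly changes)

I turn the question round. For the row to fall, the fraction would have to drop faster than the charge grows. In the readings ring stays a steady share of ring plus starting material, so I read that pair at the last reading of each run: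

share of ring in the pair: noon 0.338, dawn 0.354

pair, as fraction of the charge: noon 15.4%, dawn 11.3%

ln(noon fraction / dawn fraction) / ln(dawn charge / noon charge) = 0.640

scatter of this reading = 0.161

I call this ratio the steepness, the downward slope of a log-log plot of fraction against charge. At one fixed time, and with ring a constant share of the pair, ring in mM rises between two charges while the steepness is below 1 and falls while it is above. This reading stands 2.24 scatters below that line. The row feels the remainder, 0.360, so if the steepness and the share hold across the row, I reckon ring grows from south-west to north by

(north charge / south-west charge)^remainder = 1.42

I commit to a row that rises all the way.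

The forecast gives 0.0195 mM, 0.022 mM and 0.0245 mM, rises all the way: “The second-order loss makes the final ring level saturate, but it still rises with charge.” Its growth from first to last, 1.26, is smaller than my 1.42.

The flask gives 0.0199 mM, 0.0227 mM and 0.0250 mM, rises all the way.

    starting material ⇌ ring (K = 0.520, k = 0.0330 s⁻¹)
    ring ⇌ isomer of the product (K = 0.690, k = 0.00760 s⁻¹)
    starting material → decomposition product (k = 2.20 × 10⁻⁵ s⁻¹)
    2 starting material → open dimer (k = 58.0 M⁻¹ s⁻¹)

From the ring fractions at the end, the steepness from south-west to north is 0.767, below 1. Carried from south-east to north, my 0.640 gives 0.0269 mM, and north holds 0.0250 mM. In south-west, starting material and ring relax by their own step with a half-life of 0.120 min, shorter than the 5.0 min of the run, while the step to open dimer passes the midpoint of its turnover up to the end of the run at 0.532 min. At 5.00 min south-west holds 75.6% of its charge as open dimer, and ring is made at 0.464 of the rate at which it is used up, each step taken net.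

The earlier runs and the new flask are calculated on assumed constants; noise was put on by code.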